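**Plan**

- Retrosynthesis: cut the palmitate C–O bond and the C(=O)–CH= bond of the enone, then in one operation O1–C2 of the pyran and the CH2–C(=O) bond of the C2 arm, then the C8–CHO bond and the C4a–CH2 bond.
- Enabling feature: C2 of the chroman carries O1, a methyl group and a CH2–C(=O) arm. This is the pattern left when a phenol oxygen adds to a 1,1-disubstituted alkene on palladium and the β-hydrogen-free alkylpalladium takes up CO.
- Forward: 3,5-dimethoxybenzyl alcohol supplies the benzene ring. The 3-methylbut-3-enyl chain is joined at the carbon between the two methoxy groups, one methoxy is opened to the phenol, and the formyl carbon is placed ortho to it and masked as a dioxane acetal.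
- The pyran, the only ring made, is then closed with one-carbon extension to the acetate. Ester to Weinreb amide to enone, silyl ether to palmitate, and acetal to aldehyde finish the route.
- Stereochemistry: the single stereocenter C2 (S) comes from ligand-controlled enantioface selection in the ring closure. It is quaternary, and no strong base is used once the β-aryloxy ketone exists.

Key step: step 7

Remark: chroman numbering (O1, C2, C3, C4, C4a, C5 to C8, C8a) is used; (S,S)-Bn-BOXAX is assumed to give 2S, by analogy with the tocopherol-type sense of this closure on related 2-(3-methylbut-3-enyl)phenols, and the (R,R) ligand would be used if the sense proved opposite.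

**Route**

Step 1
Reactants: 1 3,5-dimethoxybenzyl alcohol
Product: 2 [(3,5-dimethoxyphenyl)methoxy]triisopropylsilane
Conditions: TIPSCl, imidazole, DMF, rt
Reagents that add atoms: triisopropylsilyl chloride, CC(C)[Si](Cl)(C(C)C)C(C)C
Why: Imidazole-promoted silylation of a primary benzylic alcohol; the triisopropylsilyl ether is chosen because it should outlast butyllithium, hot thiolate and weakly acidic methanol.

Step 2
Reactants: 2 [(3,5-dimethoxyphenyl)methoxy]triisopropylsilane
Product: 4 [(4-iodo-3,5-dimethoxyphenyl)methoxy]triisopropylsilane, via 4-lithio aryl silyl ether 3 (not isolated)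
Conditions: n-BuLi, THF, 0 °C to rt; then I2, −78 °C to rt
Reagents that add atoms: iodine, II; n-butyllithium, [Li]CCCC (lithium only in intermediate 3)
Why: Directed ortho-metalation removes the proton between the two methoxy groups through cooperative coordination of both oxygens, and iodine traps the aryllithium at that carbon only, the bulky silyl group shielding the benzylic position.

Step 3
Reactants: 4 [(4-iodo-3,5-dimethoxyphenyl)methoxy]triisopropylsilane; 5 4-bromo-2-methylbut-1-ene
Product: 7 {[3,5-dimethoxy-4-(3-methylbut-3-en-1-yl)phenyl]methoxy}triisopropylsilane, via (3-methylbut-3-enyl)zinc bromide 6 (not isolated)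
Conditions: 5, Zn dust, LiCl, THF, 50 °C; then 4, Pd(OAc)2 (2 mol%), SPhos (4 mol%), THF, 60 °C
Reagents that add atoms: 4-bromo-2-methylbut-1-ene 5, C=C(C)CCBr; zinc, [Zn] (only in intermediate 6)
Why: Negishi cross-coupling of a primary alkylzinc bromide with an aryl iodide, in which the bulky electron-rich biaryl phosphine should make oxidative addition and reductive elimination at the doubly ortho-substituted carbon faster than β-hydride elimination.

Step 4
Reactants: 7 {[3,5-dimethoxy-4-(3-methylbut-3-en-1-yl)phenyl]methoxy}triisopropylsilane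
Product: 8 3-methoxy-2-(3-methylbut-3-en-1-yl)-5-(triisopropylsilyloxymethyl)phenol
Conditions: NaSEt, DMF, 120 °C
Reagents that add atoms: none
Why: Thiolate O-demethylation of an aryl methyl ether (SN2 at methyl); the two methoxy groups are equivalent, and the phenoxide formed after the first cleavage should protect the second.

Step 5
Reactants: 8 3-methoxy-2-(3-methylbut-3-en-1-yl)-5-(triisopropylsilyloxymethyl)phenol; 9 paraformaldehyde
Product: 10 2-hydroxy-4-methoxy-3-(3-methylbut-3-en-1-yl)-6-(triisopropylsilyloxymethyl)benzaldehyde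
Conditions: MgCl2, Et3N, (CH2O)n, THF, reflux
Reagents that add atoms: paraformaldehyde 9, C=O
Why: Magnesium-mediated ortho-formylation of a phenol (Casnati–Skattebøl), in which the magnesium phenoxide delivers formaldehyde to the only free ortho carbon and a second formaldehyde oxidises the benzylic alkoxide to the aldehyde, leaving the para position untouched.

Step 6
Reactants: 10 2-hydroxy-4-methoxy-3-(3-methylbut-3-en-1-yl)-6-(triisopropylsilyloxymethyl)benzaldehyde
Product: 11 2-(5,5-dimethyl-1,3-dioxan-2-yl)-5-methoxy-6-(3-methylbut-3-en-1-yl)-3-(triisopropylsilyloxymethyl)phenol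
Conditions: 2,2-dimethylpropane-1,3-diol, PPTS (cat.), benzene, reflux, Dean–Stark
Reagents that add atoms: 2,2-dimethylpropane-1,3-diol, OCC(C)(C)CO
Why: Acid-catalysed acetalisation with azeotropic removal of water, using a pyridinium acid too weak to protonate the 1,1-disubstituted alkene and a neopentyl-glycol dioxane chosen as the most hydrolysis-resistant common aldehyde acetal.

Step 7
Reactants: 11 2-(5,5-dimethyl-1,3-dioxan-2-yl)-5-methoxy-6-(3-methylbut-3-en-1-yl)-3-(triisopropylsilyloxymethyl)phenol; 12 carbon monoxide; 13 methanol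
Product: 16 methyl 2-[(2S)-8-(5,5-dimethyl-1,3-dioxan-2-yl)-5-methoxy-2-methyl-7-(triisopropylsilyloxymethyl)chroman-2-yl]acetate, via alkylpalladium trifluoroacetate 14 (not isolated), via acylpalladium trifluoroacetate 15 (not isolated)
Conditions: Pd(OCOCF3)2 (5 mol%), (S,S)-Bn-BOXAX (20 mol%), p-benzoquinone (4 equiv), CO (1 atm), MeOH, rt
Reagents that add atoms: carbon monoxide 12, [C-]#[O+]; methanol 13, CO
Why: Divalent palladium carrying the binaphthyl bis(oxazoline) binds the alkene and the phenol oxygen adds to its internal carbon to form O1–C2; the resulting alkylpalladium 14 has a quaternary β-carbon and so cannot eliminate, inserts CO to give 15, and methanol cleaves the acyl–palladium bond to form the CH2–C(=O) bond, while benzoquinone reoxidises the zerovalent palladium. The closest known reaction type is the enantioselective domino Wacker cyclisation and methoxycarbonylation of 2-(3-methylbut-3-enyl)phenols to 2-methylchroman-2-ylacetates, including phenols with a second ortho substituent. The pyran ring closes in the 6-exo-trig mode. The new stereocenter C2 (S) is controlled by the chiral ligand, which selects the alkene face presented to the phenoxide. The step needs enantioface selection, oxygen attack at the internal alkene carbon and carbonylation in place of elimination; the 1,1-disubstituted alkene on a two-carbon tether secures the last two. Masking the aldehyde as the acetal keeps the phenol free of a hydrogen bond to a carbonyl, and the excess basic ligand should buffer the trifluoroacetic acid so that the dioxane and the silyl ether persist in methanol.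

Step 8
Reactants: 16 methyl 2-[(2S)-8-(5,5-dimethyl-1,3-dioxan-2-yl)-5-methoxy-2-methyl-7-(triisopropylsilyloxymethyl)chroman-2-yl]acetate
Product: 17 2-[(2S)-8-(5,5-dimethyl-1,3-dioxan-2-yl)-5-methoxy-2-methyl-7-(triisopropylsilyloxymethyl)chroman-2-yl]-N-methoxy-N-methylacetamide
Conditions: MeNH(OMe)·HCl, i-PrMgCl, THF, −20 to 0 °C
Reagents that add atoms: N,O-dimethylhydroxylamine hydrochloride, CNOC.Cl
Why: Ester aminolysis by the magnesium amide of N,O-dimethylhydroxylamine (Weinreb amide formation) at low temperature, to which acetal, silyl ether and the quaternary centre are inert.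

Step 9
Reactants: 17 2-[(2S)-8-(5,5-dimethyl-1,3-dioxan-2-yl)-5-methoxy-2-methyl-7-(triisopropylsilyloxymethyl)chroman-2-yl]-N-methoxy-N-methylacetamide
Product: 18 2-[(2S)-8-(5,5-dimethyl-1,3-dioxan-2-yl)-7-(hydroxymethyl)-5-methoxy-2-methylchroman-2-yl]-N-methoxy-N-methylacetamide
Conditions: TBAF, THF, 0 °C to rt
Reagents that add atoms: none
Why: Fluoride cleavage of the silyl ether, placed before the ketone exists so that basic fluoride never meets a β-aryloxy ketone and the acetal beside the free hydroxymethyl group sees only base.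

Step 10
Reactants: 18 2-[(2S)-8-(5,5-dimethyl-1,3-dioxan-2-yl)-7-(hydroxymethyl)-5-methoxy-2-methylchroman-2-yl]-N-methoxy-N-methylacetamide; 19 (2-methylprop-1-enyl)magnesium bromide
Product: 21 1-[(2S)-8-(5,5-dimethyl-1,3-dioxan-2-yl)-7-(hydroxymethyl)-5-methoxy-2-methylchroman-2-yl]-4-methylpent-3-en-2-one, via magnesium hemiaminal adduct 20 (not isolated)
Conditions: 19 (3 equiv), THF, 0 °C; then aq. NH4Cl
Reagents that add atoms: (2-methylprop-1-enyl)magnesium bromide 19, CC(C)=C[Mg]Br
Why: Weinreb ketone synthesis, in which the first equivalent of Grignard reagent deprotonates the alcohol and the second adds once to give a chelated tetrahedral adduct that releases the enone only on quench, so over-addition and base-induced opening of the pyran should not occur.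

Step 11
Reactants: 21 1-[(2S)-8-(5,5-dimethyl-1,3-dioxan-2-yl)-7-(hydroxymethyl)-5-methoxy-2-methylchroman-2-yl]-4-methylpent-3-en-2-one; 22 palmitoyl chloride
Product: 23 [(2S)-8-(5,5-dimethyl-1,3-dioxan-2-yl)-5-methoxy-2-methyl-2-(4-methyl-2-oxopent-3-en-1-yl)chroman-7-yl]methyl hexadecanoate
Conditions: 22, pyridine, DMAP (cat.), CH2Cl2, 0 °C to rt
Reagents that add atoms: palmitoyl chloride 22, CCCCCCCCCCCCCCCC(=O)Cl
Why: DMAP-catalysed acylation of the primary benzylic alcohol by an acid chloride under mildly basic conditions that should leave the acetal, the enone and the stereocenter alone.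

Step 12
Reactants: 23 [(2S)-8-(5,5-dimethyl-1,3-dioxan-2-yl)-5-methoxy-2-methyl-2-(4-methyl-2-oxopent-3-en-1-yl)chroman-7-yl]methyl hexadecanoate
Product: 24 [(2S)-8-formyl-5-methoxy-2-methyl-2-(4-methyl-2-oxopent-3-en-1-yl)chroman-7-yl]methyl hexadecanoate (CNP0228756.1)
Conditions: aq. HCl (1 M), THF, rt
Reagents that add atoms: water, O
Why: Acid-catalysed acetal hydrolysis, helped by the para methoxy group and the ortho ring oxygen that stabilise the oxocarbenium ion, so dilute acid at room temperature should suffice and spare the palmitate, the enone and the tertiary aryl ether.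

**Compound list**

1 | 3,5-dimethoxybenzyl alcohol | COc1cc(CO)cc(OC)c1 | starting material
2 | [(3,5-dimethoxyphenyl)methoxy]triisopropylsilane | COc1cc(CO[Si](C(C)C)(C(C)C)C(C)C)cc(OC)c1 | intermediate
3 | [2,6-dimethoxy-4-(triisopropylsilyloxymethyl)phenyl]lithium (not isolated) | [Li]c1c(OC)cc(CO[Si](C(C)C)(C(C)C)C(C)C)cc1OC | intermediate
4 | [(4-iodo-3,5-dimethoxyphenyl)methoxy]triisopropylsilane | Ic1c(OC)cc(CO[Si](C(C)C)(C(C)C)C(C)C)cc1OC | intermediate
5 | 4-bromo-2-methylbut-1-ene | C=C(C)CCBr | starting material
6 | (3-methylbut-3-enyl)zinc bromide (not isolated) | C=C(C)CC[Zn]Br | intermediate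
7 | {[3,5-dimethoxy-4-(3-methylbut-3-en-1-yl)phenyl]methoxy}triisopropylsilane | C=C(C)CCc1c(OC)cc(CO[Si](C(C)C)(C(C)C)C(C)C)cc1OC | intermediate
8 | 3-methoxy-2-(3-methylbut-3-en-1-yl)-5-(triisopropylsilyloxymethyl)phenol | C=C(C)CCc1c(OC)cc(CO[Si](C(C)C)(C(C)C)C(C)C)cc1O | intermediate
9 | paraformaldehyde (formaldehyde equivalent) | C=O | starting material
10 | 2-hydroxy-4-methoxy-3-(3-methylbut-3-en-1-yl)-6-(triisopropylsilyloxymethyl)benzaldehyde | C=C(C)CCc1c(OC)cc(CO[Si](C(C)C)(C(C)C)C(C)C)c(C=O)c1O | intermediate
11 | 2-(5,5-dimethyl-1,3-dioxan-2-yl)-5-methoxy-6-(3-methylbut-3-en-1-yl)-3-(triisopropylsilyloxymethyl)phenol | C=C(C)CCc1c(OC)cc(CO[Si](C(C)C)(C(C)C)C(C)C)c(C2OCC(C)(C)CO2)c1O | intermediate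
12 | carbon monoxide | [C-]#[O+] | starting material
13 | methanol | CO | starting material
14 | (2S)-chroman-2-ylmethylpalladium trifluoroacetate, bis(oxazoline) ligand not drawn (not isolated) | CC(C)[Si](C(C)C)(C(C)C)OCc1cc(OC)c2c(c1C3OCC(C)(C)CO3)O[C@](C)(C[Pd]OC(=O)C(F)(F)F)CC2 | intermediate
15 | (2S)-chroman-2-ylacetylpalladium trifluoroacetate, bis(oxazoline) ligand not drawn (not isolated) | CC(C)[Si](C(C)C)(C(C)C)OCc1cc(OC)c2c(c1C3OCC(C)(C)CO3)O[C@](C)(CC(=O)[Pd]OC(=O)C(F)(F)F)CC2 | intermediate
16 | methyl 2-[(2S)-8-(5,5-dimethyl-1,3-dioxan-2-yl)-5-methoxy-2-methyl-7-(triisopropylsilyloxymethyl)chroman-2-yl]acetate | CC(C)[Si](C(C)C)(C(C)C)OCc1cc(OC)c2c(c1C3OCC(C)(C)CO3)O[C@](C)(CC(=O)OC)CC2 | intermediate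
17 | 2-[(2S)-8-(5,5-dimethyl-1,3-dioxan-2-yl)-5-methoxy-2-methyl-7-(triisopropylsilyloxymethyl)chroman-2-yl]-N-methoxy-N-methylacetamide | CC(C)[Si](C(C)C)(C(C)C)OCc1cc(OC)c2c(c1C3OCC(C)(C)CO3)O[C@](C)(CC(=O)N(C)OC)CC2 | intermediate
18 | 2-[(2S)-8-(5,5-dimethyl-1,3-dioxan-2-yl)-7-(hydroxymethyl)-5-methoxy-2-methylchroman-2-yl]-N-methoxy-N-methylacetamide | OCc1cc(OC)c2c(c1C3OCC(C)(C)CO3)O[C@](C)(CC(=O)N(C)OC)CC2 | intermediate
19 | (2-methylprop-1-enyl)magnesium bromide (commercial THF solution) | CC(C)=C[Mg]Br | starting material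
20 | bis(bromomagnesium) hemiaminal adduct of 18, mixture at the new aminal carbon (not isolated) | Br[Mg]OCc1cc(OC)c2c(c1C3OCC(C)(C)CO3)O[C@](C)(CC(O[Mg]Br)(N(C)OC)C=C(C)C)CC2 | intermediate
21 | 1-[(2S)-8-(5,5-dimethyl-1,3-dioxan-2-yl)-7-(hydroxymethyl)-5-methoxy-2-methylchroman-2-yl]-4-methylpent-3-en-2-one | OCc1cc(OC)c2c(c1C3OCC(C)(C)CO3)O[C@](C)(CC(=O)C=C(C)C)CC2 | intermediate
22 | palmitoyl chloride | CCCCCCCCCCCCCCCC(=O)Cl | starting material
23 | [(2S)-8-(5,5-dimethyl-1,3-dioxan-2-yl)-5-methoxy-2-methyl-2-(4-methyl-2-oxopent-3-en-1-yl)chroman-7-yl]methyl hexadecanoate | CCCCCCCCCCCCCCCC(=O)OCc1cc(OC)c2c(c1C3OCC(C)(C)CO3)O[C@](C)(CC(=O)C=C(C)C)CC2 | intermediate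
24 | [(2S)-8-formyl-5-methoxy-2-methyl-2-(4-methyl-2-oxopent-3-en-1-yl)chroman-7-yl]methyl hexadecanoate (CNP0228756.1) | CCCCCCCCCCCCCCCC(=O)OCc1cc(OC)c2c(c1C=O)O[C@](C)(CC(=O)C=C(C)C)CC2 | target

**Count and risks**

Total step count: 12. Longest linear sequence: 12 steps, from 1 to 24.

Steps most likely to fail:

1. Step 7. The acetal-bearing ortho carbon may crowd the palladium-bound phenoxide, so that discrimination between the two alkene faces erodes. Fallback: setting out from 11, the cyclisation and carbonylation are run without stereocontrol (Pd(OCOCF3)2, 2,2'-bipyridine, p-benzoquinone, CO, MeOH, rt) to give racemic methyl 2-[8-(5,5-dimethyl-1,3-dioxan-2-yl)-5-methoxy-2-methyl-7-(triisopropylsilyloxymethyl)chroman-2-yl]acetate F1. The enantiomers are then separated by preparative chromatography on a chiral stationary phase, and the (S) enantiomer is 16, where the route is rejoined.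

2. Step 6. Under the acid the phenol may add to the alkene in the Markovnikov sense, closing an achiral 2,2-dimethylchroman, or the hindered hydrogen-bonded aldehyde may acetalise incompletely. Fallback: setting out from 10, the free salicylaldehyde is taken directly through the conditions of step 7 to methyl 2-[(2S)-8-formyl-5-methoxy-2-methyl-7-(triisopropylsilyloxymethyl)chroman-2-yl]acetate F2. This compound holds neither alkene nor phenol and is acetalised without risk (2,2-dimethylpropane-1,3-diol, TsOH, benzene, reflux) to return to the route at 16.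

3. Step 3. Oxidative addition and transmetalation at the doubly ortho-substituted iodide may be slow enough for protodeiodination or for β-hydride elimination from the alkylpalladium to take over. Fallback: setting out from 2, the aryllithium 3 is quenched with DMF to give 2,6-dimethoxy-4-(triisopropylsilyloxymethyl)benzaldehyde F3. Aldol condensation with acetone (aq. NaOH) gives (E)-4-[2,6-dimethoxy-4-(triisopropylsilyloxymethyl)phenyl]but-3-en-2-one F4. Hydrogenation of the alkene (H2, palladium on carbon (Pd/C), EtOAc) gives 4-[2,6-dimethoxy-4-(triisopropylsilyloxymethyl)phenyl]butan-2-one F5. Wittig methylenation (Ph3P=CH2 from methyltriphenylphosphonium bromide and KOt-Bu, THF) returns to the route at 7.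

**Further compounds**

F1 | step 7 | racemic methyl 2-[8-(5,5-dimethyl-1,3-dioxan-2-yl)-5-methoxy-2-methyl-7-(triisopropylsilyloxymethyl)chroman-2-yl]acetate | CC(C)[Si](C(C)C)(C(C)C)OCc1cc(OC)c2c(c1C3OCC(C)(C)CO3)OC(C)(CC(=O)OC)CC2
F2 | step 6 | methyl 2-[(2S)-8-formyl-5-methoxy-2-methyl-7-(triisopropylsilyloxymethyl)chroman-2-yl]acetate | CC(C)[Si](C(C)C)(C(C)C)OCc1cc(OC)c2c(c1C=O)O[C@](C)(CC(=O)OC)CC2
F3 | step 3 | 2,6-dimethoxy-4-(triisopropylsilyloxymethyl)benzaldehyde | O=Cc1c(OC)cc(CO[Si](C(C)C)(C(C)C)C(C)C)cc1OC
F4 | step 3 | (E)-4-[2,6-dimethoxy-4-(triisopropylsilyloxymethyl)phenyl]but-3-en-2-one | CC(=O)/C=C/c1c(OC)cc(CO[Si](C(C)C)(C(C)C)C(C)C)cc1OC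
F5 | step 3 | 4-[2,6-dimethoxy-4-(triisopropylsilyloxymethyl)phenyl]butan-2-one | CC(=O)CCc1c(OC)cc(CO[Si](C(C)C)(C(C)C)C(C)C)cc1OC
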